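The data are simulated with constants of no real substance.

**Closed books.** In this closed flask we account for the electrophile charged as electrophile plus target, because at 10.0 h the two autumn readings sum to 99.9%. So we keep a ledger in percent of the electrophile charged, with three entries: burst, slow gain and unreacted electrophile.

all flasks: electrophile 0.25 M
- autumn: nucleophile 1 equiv; free base 3 equiv; protic impurity 5 mM; temperature −20 °C; the very flask that is asked about, followed so far
- spring: nucleophile 1 equiv; free base 3 equiv; protic impurity 5 mM; temperature −14 °C; run made earlier
- flask: nucleophile 1.00 equiv; free base 3.00 equiv; protic impurity 5.00 mM; temperature −20 °C; time 12 h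

| run | time / h | target / % | electrophile / % |
|---|---|---|---|
| autumn | 1.33 | 50.7 | 48.0 |
| autumn | 3.00 | 56.4 | 44.3 |
| autumn | 6.00 | 61.1 | 38.3 |
| autumn | 10.0 | 68.2 | 31.7 |
| spring | 1.33 | 56.3 | 43.6 |
| spring | 3.00 | 63.9 | 35.7 |
| spring | 6.00 | 73.2 | 26.0 |
| spring | 10.0 | 82.0 | 18.4 |

(readings scatter by 0.5 percentage points)

- south-east: at 12 h raise the temperature by 25 K, then wait 6.0 h
- north-west: change nothing and wait 6.0 h more
- south-west: at 12 h take out 90% of the target then present, then wait 6.0 h
- east: at 12 h add free base, 50.0% of the amount charged, then wait 6.0 h
- west: at 12 h add free base, 100% of the amount charged, then wait 6.0 h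

- what is taken out of target is counted as made
- additions bring no volume worth counting

1. target, in percent of the electrophile first charged, at 12 h
2. the remedy with the largest gain of target, or "none" below 2 percentage points (south-east / north-west / south-west / east / west / none)
3. target present, with what was taken out counted in, in percent of the electrophile first charged, after south-west
4. target present, with what was taken out counted in, in percent of the electrophile first charged, after west

**Burst entry.** From 3.00 h the autumn target climbs nearly straight, and the line through the readings at 3.00 h and 10.0 h, run back to time zero, stands at 51.3%. This is the burst share, the part of the nucleophile charge that has become target at the foot of the slow line. Electrophile and nucleophile were charged equally, yet about half of the electrophile remains there. We read this as nucleophile held back in a form the readings do not show, so we expect the entry to scale with the nucleophile charge. The same line through the spring run, at −14 °C, gives 56.1%, higher, so we carry the autumn share, as a reading at the temperature of the flask.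

**Slow entry.** We treat the slow gain as a correction to the burst: by 12 h the autumn line adds 20 percentage points. Our ledger for the flask then closes at 71.6% target and 28.4% electrophile.

**The forecast.** The forecast gives 71% at 12 h, slightly below our figure. It names south-east as best, with 78% after south-west and 85% after west, cautioning that “The role of base is unproven”.

**The result.** The flask gave 70.9%, and south-east was best, gaining 27 points. South-west gave 77.6%, and west gave 79.9%, which is 5.1 points below the forecast.

    electrophile + nucleophile → acid set free + target (k = 16.0 M⁻¹ h⁻¹, Ea = 43.0 kJ mol⁻¹)
    nucleophile + acid set free ⇌ protonated nucleophile, settled at all times (K = 3300 M⁻¹, ΔH = −58.0 kJ mol⁻¹)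
    acid set free + free base ⇌ salt of the base (K = 650 M⁻¹, k = 1.40 M⁻¹ h⁻¹, Ea = 59.0 kJ mol⁻¹, ΔH = −61.0 kJ mol⁻¹)
    protic impurity + free base → quenched reagent (k = 6.00 M⁻¹ h⁻¹, Ea = 41.0 kJ mol⁻¹)
    (constants at −20 °C)

**The ledger again.** Against the burst share, the flask's slow entry is 20 points, and at 12.0 h it held 0.0699 M protonated nucleophile with 1.11% of its nucleophile free. For the neighbouring flask with 0.400 equiv nucleophile, the burst share gives a first entry of 20.5%. Its target at 12.0 h is 35.4%, which leaves a slow entry of 15 points and 64.6% electrophile unreacted.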